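All runs were computed for substances that don't exist, noise included.

**The product.** L is what you are after: where does it stand at the end of theta and of beta?

| setting | south | theta | beta |
|---|---|---|---|
| E | 0.025 M | 0.050 M | 0.050 M |
| D | 6.5 mM (held) | 6.5 mM (held) | 6.5 mM (held) |
| temperature | 20 °C | 20 °C | 40 °C |
| remark | run made earlier |  |  |
| time |  | 50 h | 50 h |

- south (time / h: L / %, E / %): 0.417: 3, 96; 1.00: 8, 92; 2.00: 15, 83; 5.00: 25, 58

(scatter of a reading: 2 percentage points)

- at the start none of D is in solution
- the earlier runs do not show what temperature does; that part of a forecast is a guess

- the best flask by amount of L, in percent of the E charged; "all alike" if 1.5 percentage points covers them all (theta / beta / all alike)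
- amount of L at the end, in percent of the E charged, theta
- amount of L at the end, in percent of the E charged, beta

**Start and slope.** In the south run, L has 8% at 1.00 h, as E has lost 8.00%, a ratio that carries the scatter of both readings. Compare the two rates later on. Call the catch, or differential yield, the L gained per E lost over an interval. From 2.00 h to 5.00 h it reads 0.400, with each reading carrying 2 percentage points, so I use it as a rough reading and claim no fall from the early ratio. At the last reading, E lost stands at 10.5 mM and L at 6.25 mM.

**The level.** I assume that whatever consumes L also consumes E. I assume further, as a guess that one run cannot test, that L against E lost, in concentration, follows one curve whatever the charge, and that L levels where E ends. On that guess theta passes the same point and runs on at the catch until its charge of E is lost, which levels at 44.1%. The readings are silent on temperature, so I guess the same for beta and call the two alike.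

**The forecast.** It differs from my levels: 1% in theta, 0.2% in beta, all alike, on the ground that “L is an intermediate, going on to something unseen”.

**The flasks.** Theta ends higher than beta, at 42.3% against 37.1%.

    E + J → L (k = 14.0 /M/h, Ea = 71.0 kJ/mol)
    E → G (k = 0.00590 /h, Ea = 103 kJ/mol)
    2 E → X (k = 0.400 /M/h, Ea = 69.0 kJ/mol)
    E + L → Z (k = 2.10 /M/h, Ea = 56.0 kJ/mol)
    D ⇌ J, rate k5*(csat - [J]) (kL = 2.40 /h)
    (constants at 20 °C)

**While E lasted.** In theta at 25.0 h, E was down to 3.58%, with L at 41.1% and Z at 34.1%. E + J → L and E + L → Z had run side by side while E was there, and from then to 50.0 h the catch reads 0.332. With 0.105% of E left, theta's L holds at 42.3% at 500 h. For beta's neighbour at 40 °C, charged with 0.020 M of E, the point and catch read at 20 °C give 50.2%, and that flask ends at 58.1%.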